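**Retrosynthetic overview**

1. The ester is put on O9 last, by acylating the cis-8,9-diol. The C7–isopropenyl bond and the C8 hydroxyl come from trans-diaxial opening of a 7α,8α-epoxide, made by hydroxyl-directed epoxidation of a C7=C8 alkene bearing a 9α-hydroxyl. That allylic alcohol comes by Wharton transposition from the ring B enone C7(=O)–C8=C9.
2. Ring B (C5–C6–C7–C8–C9–C10) is never closed as a six-membered ring. Its enone is made in step 8 from a cyclopentane ring (C5, C6, C7, C9, C10) by inserting C8 into the C7–C9 bond, through oxidative scission of a 7-silyloxy cyclopropane (Ito–Saegusa ring expansion).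
3. Enabling feature: C7 sits next to the two oxygenated carbons C8 and C9, so it can carry a temporary carbonyl. Its enol ether double bond C7=C9 inside the five-membered ring takes up the future C8 as a temporary cyclopropane carbon, and the donor oxygen on C7 weakens the C7–C9 bond shared by the three- and five-membered rings.
4. The five-membered ring comes from an aldol condensation (C9=C10) of a 1,4-diketone on ring A. Dissolving-metal reduction then sets the trans ring fusion at C10 and gives the C7=C9 enolate regiospecifically. Ring A with C2, C4 and C5 comes from (S)-carvone.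
5. Order of ring formation: ring A (from carvone), then the cyclopentenone ring, then the temporary cyclopropane, then ring B by ring expansion.

Key step: step 8

Remark on labels: C1–C10 are the decalin carbons of the target (ring A = C1–C5 and C10, ring B = C5–C10, methyls on C4 and C5); β is the face of the C5 methyl and α the opposite face; in the hydrindane intermediates C8 is absent and the other labels are kept.
Remark on the acid: (2E)-3-methylpent-2-enoic acid is taken to be purchasable as the pure E isomer.

**Route**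

Step 1
Reactants: 1 (S)-(+)-carvone
Product: 3 (2R,3S,5S)-2,3-dimethyl-2-(prop-2-en-1-yl)-5-(prop-1-en-2-yl)cyclohexan-1-one, via lithium enolate 2 (not isolated)
Conditions: Me2CuLi, Et2O, 0 °C; then allyl bromide, THF/HMPA, −20 °C → rt
Reagents that add atoms: lithium dimethylcuprate, [Li+].C[Cu-]C; allyl bromide, C=CCBr
Why: Tandem conjugate addition–enolate alkylation: the cuprate should add anti to the isopropenyl-bearing stereocentre (this sets C4), and the regiodefined enolate 2 should be allylated by axial attack anti to the new pseudoaxial methyl, which sets the quaternary C5 with the two methyls cis.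

Step 2
Reactants: 3 (2R,3S,5S)-2,3-dimethyl-2-(prop-2-en-1-yl)-5-(prop-1-en-2-yl)cyclohexan-1-one
Product: 4 (2R,3S,5S)-2,3-dimethyl-2-(2-oxopropyl)-5-(prop-1-en-2-yl)cyclohexan-1-one
Conditions: PdCl2 (10 mol %), CuCl, O2 (1 atm), DMF/H2O, rt
Reagents that add atoms: water, O
Why: Tsuji–Wacker oxidation: the monosubstituted allyl alkene should be oxidised with Markovnikov selectivity to the methyl ketone while the 1,1-disubstituted isopropenyl group is left alone; no stereocentre is formed.

Step 3
Reactants: 4 (2R,3S,5S)-2,3-dimethyl-2-(2-oxopropyl)-5-(prop-1-en-2-yl)cyclohexan-1-one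
Product: 5 (5S,7S,7aR)-7,7a-dimethyl-5-(prop-1-en-2-yl)-1,4,5,6,7,7a-hexahydro-2H-inden-2-one
Conditions: KOH, EtOH, reflux
Reagents that add atoms: none
Why: Intramolecular aldol condensation of the 1,4-diketone: the methyl ketone enolate adds to the ring carbonyl (the future C10), and since this is the only aldol that can dehydrate, the fused cyclopentenone (C7 ketone, C9=C10) should be the thermodynamic product; no existing centre is enolisable.

Step 4
Reactants: 5 (5S,7S,7aR)-7,7a-dimethyl-5-(prop-1-en-2-yl)-1,4,5,6,7,7a-hexahydro-2H-inden-2-one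
Product: 8 (5S,7S,7aR)-7,7a-dimethyl-2-oxo-1,4,5,6,7,7a-hexahydro-2H-inden-5-yl acetate, via methoxy hydroperoxide 6 (not isolated), via peracetate 7 (not isolated)
Conditions: O3, CH2Cl2/MeOH, −78 °C; then Ac2O, Et3N, DMAP (cat.), 0 °C → rt
Reagents that add atoms: ozone, [O-][O+]=O; methanol, CO
Why: Chemoselective ozonolysis followed by Criegee rearrangement: ozone should attack the electron-rich isopropenyl alkene much faster than the conjugated enone, methanol traps the carbonyl oxide as 6, and acetylation to 7 triggers migration of ring carbon C2 from carbon to oxygen with retention, so the acetyl group of 8 is the former C(CH3) of the isopropenyl group and O2 keeps the α configuration.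

Step 5
Reactants: 8 (5S,7S,7aR)-7,7a-dimethyl-2-oxo-1,4,5,6,7,7a-hexahydro-2H-inden-5-yl acetate
Product: 9 (5S,7S,7aR)-5-hydroxy-7,7a-dimethyl-1,4,5,6,7,7a-hexahydro-2H-inden-2-one
Conditions: K2CO3 (cat.), MeOH, 0 °C
Reagents that add atoms: none
Why: Base-catalysed transesterification of the acetate under conditions that should be too mild for γ-deprotonation of the enone; C2 is untouched.

Step 6
Reactants: 9 (5S,7S,7aR)-5-hydroxy-7,7a-dimethyl-1,4,5,6,7,7a-hexahydro-2H-inden-2-one
Product: 11 (3aS,5S,7S,7aR)-7,7a-dimethyl-2,5-bis(trimethylsilyloxy)-3a,4,5,6,7,7a-hexahydro-1H-indene, via dilithium enolate alkoxide 10 (not isolated)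
Conditions: Li, NH3 (l)/THF, −78 °C; NH3 evaporated; then TMSCl, Et3N, THF, −78 → 0 °C
Reagents that add atoms: chlorotrimethylsilane, C[Si](C)(C)Cl
Why: Dissolving-metal (Birch-type) reduction of the enone with regiospecific enolate trapping: two electrons and the proton of the C2 hydroxyl convert 9 into 10, C10 should be protonated on the α face anti to the adjacent C5 methyl (trans ring fusion), and silylation fixes the enolate as the C7=C9 silyl enol ether and caps O2.

Step 7
Reactants: 11 (3aS,5S,7S,7aR)-7,7a-dimethyl-2,5-bis(trimethylsilyloxy)-3a,4,5,6,7,7a-hexahydro-1H-indene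
Product: 12 7,9-cyclopropane of 11 (C8 methylene on the α face; 2α,7-bis(trimethylsilyloxy)-4β,5β-dimethyl-10αH)
Conditions: Et2Zn, CH2I2, CH2Cl2, 0 °C → rt
Reagents that add atoms: diiodomethane, ICI
Why: Simmons–Smith cyclopropanation (diethylzinc variant): the electron-rich silyl enol ether is the only alkene and should take up CH2 (the future C8) mainly from the α face opposite to the C5 methyl; the two new stereocentres (C7, C9) are erased in step 8, so either diastereomer can be used.

Step 8
Reactants: 12 7,9-cyclopropane of 11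
Product: 14 (4aS,6S,8S,8aR)-6-hydroxy-8,8a-dimethyl-4a,5,6,7,8,8a-hexahydronaphthalen-2(1H)-one, via chloro ketone 13 (not isolated)
Conditions: FeCl3, pyridine, DMF, 0 °C → rt; then NaOAc, MeOH, reflux
Reagents that add atoms: none
Why: Ito–Saegusa ring expansion (FeCl3-mediated oxidative opening of a 1-silyloxybicyclo[n.1.0]alkane): exchange of silicon for trivalent iron on O7 and inner-sphere electron transfer give a cyclopropyloxy radical, whose β-scission breaks the C7–C9 bond shared by the three- and five-membered rings and leaves the ring-enlarged β-keto radical at C9, which abstracts chlorine from a second FeCl3 to give 13. No ring is closed: ring B (C5–C6–C7–C8–C9–C10) arises by one-carbon expansion of the cyclopentane, C8 having been the cyclopropane methylene. Scission of the internal rather than the external C7–C8 bond is needed, and it is secured by formation of a secondary ring radical instead of a primary one and by release of the strain of the fused bicycle. NaOAc then removes HCl by E1cB elimination across C8–C9, the only position that is both α to the C7 carbonyl and β to chlorine, and methanol cleaves the C2 silyl ether. No new stereocentre survives (the C9 chloride is lost), so both cyclopropane diastereomers of 12 converge on one enone, and C10, which is γ to the carbonyl, keeps its configuration.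

Step 9
Reactants: 14 (4aS,6S,8S,8aR)-6-hydroxy-8,8a-dimethyl-4a,5,6,7,8,8a-hexahydronaphthalen-2(1H)-one
Product: 15 8α,9α-epoxy-2α-hydroxy-4β,5β-dimethyl-10αH-decalin-7-one
Conditions: H2O2 (30 % aq.), NaOH, MeOH, 0 °C
Reagents that add atoms: hydrogen peroxide, OO
Why: Weitz–Scheffer nucleophilic epoxidation: hydroperoxide should add to C9 from the α face, opposite to the C5 methyl that stands 1,3-syn-axial over the β face of C9, and the enolate closes onto oxygen, so that C8 and C9 both carry the epoxide oxygen α.

Step 10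
Reactants: 15 8α,9α-epoxy-2α-hydroxy-4β,5β-dimethyl-10αH-decalin-7-one
Product: 17 (1R,4aR,5S,7S,8aR)-4a,5-dimethyl-1,4,4a,5,6,7,8,8a-octahydronaphthalene-1,7-diol, via epoxy hydrazone 16 (not isolated)
Conditions: N2H4·H2O, AcOH (cat.), MeOH, 0 °C → rt
Reagents that add atoms: none
Why: Wharton transposition: the epoxy hydrazone 16 fragments with loss of N2, the C8–O bond opening as the C7=C8 alkene forms, while the C9–O bond is never broken, so the allylic hydroxyl stays α on C9.

Step 11
Reactants: 17 (1R,4aR,5S,7S,8aR)-4a,5-dimethyl-1,4,4a,5,6,7,8,8a-octahydronaphthalene-1,7-diol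
Product: 18 7α,8α-epoxy-4β,5β-dimethyl-10αH-decalin-2α,9α-diol
Conditions: mCPBA, NaHCO3, CH2Cl2, 0 °C
Reagents that add atoms: 3-chloroperoxybenzoic acid, OOC(=O)c1cccc(Cl)c1
Why: Henbest (hydroxyl-directed) epoxidation: hydrogen bonding of the peracid to the pseudo-equatorial allylic 9α-hydroxyl and shielding of the β face by the C5 methyl should both deliver oxygen to the α face of C7=C8, which sets C7 and C8.

Step 12
Reactants: 18 7α,8α-epoxy-4β,5β-dimethyl-10αH-decalin-2α,9α-diol
Product: 19 (1S,2R,3R,4aR,5S,7S,8aR)-4a,5-dimethyl-3-(prop-1-en-2-yl)decahydronaphthalene-1,2,7-triol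
Conditions: isopropenylmagnesium bromide (excess), CuI (cat.), THF, −30 → 0 °C; aq. NH4Cl
Reagents that add atoms: isopropenylmagnesium bromide, CC(=C)[Mg]Br
Why: Copper-catalysed Grignard opening of the epoxide under Fürst–Plattner control: attack at C7 from the β face through a chair-like transition state should give the trans-diaxial product (7β-isopropenyl, 8α-hydroxyl), whereas attack at C8 would need a twist-boat and is hindered by the neighbouring C9 alkoxide; the two hydroxyls are carried as magnesium alkoxides.

Step 13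
Reactants: 20 (2E)-3-methylpent-2-enoic acid
Product: 21 (2E)-3-methylpent-2-enoyl chloride
Conditions: (COCl)2, DMF (cat.), CH2Cl2, 0 °C → rt
Reagents that add atoms: oxalyl chloride, ClC(=O)C(=O)Cl
Why: Acid chloride formation by Vilsmeier-type activation under cold, base-free conditions that should not isomerise the E-trisubstituted alkene.

Step 14
Reactants: 19 (1S,2R,3R,4aR,5S,7S,8aR)-4a,5-dimethyl-3-(prop-1-en-2-yl)decahydronaphthalene-1,2,7-triol; 21 (2E)-3-methylpent-2-enoyl chloride
Product: 23 (1S,2R,3R,4aR,5S,7S,8aR)-2,7-dihydroxy-4a,5-dimethyl-3-(prop-1-en-2-yl)decahydronaphthalen-1-yl (2E)-3-methylpent-2-enoate, via stannylene acetal 22 (not isolated)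
Conditions: Bu2SnO, MeOH, reflux; solvent removed; then 21, toluene, 0 °C → rt
Reagents that add atoms: none
Why: Stannylene-acetal mediated regioselective acylation: Bu2SnO ties the cis-8,9-diol into a five-membered stannylene in which the equatorial O9 is the activated oxygen, so 21 should acylate O9 without added base and leave the axial 8- and 2-hydroxyls free; no stereocentre is touched.

**Compound list**

1 | (S)-(+)-carvone, (5S)-2-methyl-5-(prop-1-en-2-yl)cyclohex-2-en-1-one | CC1=CC[C@H](C(C)=C)CC1=O | starting material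
2 | lithium (3S,5S)-2,3-dimethyl-5-(prop-1-en-2-yl)cyclohex-1-en-1-olate | [Li+].[O-]C1=C(C)[C@@H](C)C[C@H](C(C)=C)C1 | intermediate
3 | (2R,3S,5S)-2,3-dimethyl-2-(prop-2-en-1-yl)-5-(prop-1-en-2-yl)cyclohexan-1-one | C=CC[C@]1(C)[C@@H](C)C[C@H](C(C)=C)CC1=O | intermediate
4 | (2R,3S,5S)-2,3-dimethyl-2-(2-oxopropyl)-5-(prop-1-en-2-yl)cyclohexan-1-one | CC(=O)C[C@]1(C)[C@@H](C)C[C@H](C(C)=C)CC1=O | intermediate
5 | (5S,7S,7aR)-7,7a-dimethyl-5-(prop-1-en-2-yl)-1,4,5,6,7,7a-hexahydro-2H-inden-2-one (C7 ketone, C9=C10, 2α-isopropenyl, 4β,5β-dimethyl) | O=C1C=C2C[C@@H](C(C)=C)C[C@H](C)[C@@]2(C)C1 | intermediate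
6 | 5-(1-hydroperoxy-1-methoxyethyl) analogue of 5 (both epimers at the peroxy carbon) | O=C1C=C2C[C@@H](C(C)(OC)OO)C[C@H](C)[C@@]2(C)C1 | intermediate
7 | peracetate of 6 | O=C1C=C2C[C@@H](C(C)(OC)OOC(C)=O)C[C@H](C)[C@@]2(C)C1 | intermediate
8 | (5S,7S,7aR)-7,7a-dimethyl-2-oxo-1,4,5,6,7,7a-hexahydro-2H-inden-5-yl acetate | O=C1C=C2C[C@@H](OC(C)=O)C[C@H](C)[C@@]2(C)C1 | intermediate
9 | (5S,7S,7aR)-5-hydroxy-7,7a-dimethyl-1,4,5,6,7,7a-hexahydro-2H-inden-2-one | O=C1C=C2C[C@@H](O)C[C@H](C)[C@@]2(C)C1 | intermediate
10 | dilithium (3aS,5S,7S,7aR)-7,7a-dimethyl-3a,4,5,6,7,7a-hexahydro-1H-indene-2,5-bis(olate) | [Li+].[Li+].[O-]C1=C[C@@H]2C[C@@H]([O-])C[C@H](C)[C@@]2(C)C1 | intermediate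
11 | (3aS,5S,7S,7aR)-7,7a-dimethyl-2,5-bis(trimethylsilyloxy)-3a,4,5,6,7,7a-hexahydro-1H-indene (trans-fused, 10α-H) | C[Si](C)(C)OC1=C[C@@H]2C[C@@H](O[Si](C)(C)C)C[C@H](C)[C@@]2(C)C1 | intermediate
12 | 7,9-cyclopropane of 11: C8 methylene bridging C7 and C9 on the α face, 2α,7-bis(trimethylsilyloxy)-4β,5β-dimethyl-10αH-hydrindane | C[Si](C)(C)O[C@]12C[C@H]1[C@@H]3C[C@@H](O[Si](C)(C)C)C[C@H](C)[C@@]3(C)C2 | intermediate
13 | 9-chloro-4β,5β-dimethyl-2α-(trimethylsilyloxy)-10αH-decalin-7-one (both C9 epimers) | O=C1CC(Cl)[C@@H]2C[C@@H](O[Si](C)(C)C)C[C@H](C)[C@@]2(C)C1 | intermediate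
14 | (4aS,6S,8S,8aR)-6-hydroxy-8,8a-dimethyl-4a,5,6,7,8,8a-hexahydronaphthalen-2(1H)-one (2α-hydroxy-4β,5β-dimethyl-10αH-decal-8-en-7-one) | O=C1C=C[C@@H]2C[C@@H](O)C[C@H](C)[C@@]2(C)C1 | intermediate
15 | 8α,9α-epoxy-2α-hydroxy-4β,5β-dimethyl-10αH-decalin-7-one | O=C1[C@H]2O[C@H]2[C@@H]3C[C@@H](O)C[C@H](C)[C@@]3(C)C1 | intermediate
16 | hydrazone of 15 | NN=C1[C@H]2O[C@H]2[C@@H]3C[C@@H](O)C[C@H](C)[C@@]3(C)C1 | intermediate
17 | (1R,4aR,5S,7S,8aR)-4a,5-dimethyl-1,4,4a,5,6,7,8,8a-octahydronaphthalene-1,7-diol (4β,5β-dimethyl-10αH-decal-7-ene-2α,9α-diol) | C1=C[C@@H](O)[C@@H]2C[C@@H](O)C[C@H](C)[C@@]2(C)C1 | intermediate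
18 | 7α,8α-epoxy-4β,5β-dimethyl-10αH-decalin-2α,9α-diol | C1[C@H]2O[C@H]2[C@@H](O)[C@@H]3C[C@@H](O)C[C@H](C)[C@@]13C | intermediate
19 | (1S,2R,3R,4aR,5S,7S,8aR)-4a,5-dimethyl-3-(prop-1-en-2-yl)decahydronaphthalene-1,2,7-triol (7β-isopropenyl-4β,5β-dimethyl-10αH-decalin-2α,8α,9α-triol) | C=C(C)[C@H]1C[C@]2(C)[C@@H](C)C[C@H](O)C[C@H]2[C@H](O)[C@@H]1O | intermediate
20 | (2E)-3-methylpent-2-enoic acid | CC/C(C)=C/C(=O)O | starting material
21 | (2E)-3-methylpent-2-enoyl chloride | CC/C(C)=C/C(=O)Cl | intermediate
22 | 8,9-O-(dibutylstannylene) acetal of 19 | C=C(C)[C@H]1C[C@]2(C)[C@@H](C)C[C@H](O)C[C@H]2[C@@H]3O[Sn](CCCC)(CCCC)O[C@H]13 | intermediate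
23 | (1S,2R,3R,4aR,5S,7S,8aR)-2,7-dihydroxy-4a,5-dimethyl-3-(prop-1-en-2-yl)decahydronaphthalen-1-yl (2E)-3-methylpent-2-enoate | C=C(C)[C@H]1C[C@]2(C)[C@@H](C)C[C@H](O)C[C@H]2[C@H](OC(=O)/C=C(\C)CC)[C@@H]1O | target

**Step count**

Total steps: 14. Longest linear sequence: 13 steps (steps 1–12 and 14; step 13 is a one-step side branch).

**Steps most likely to fail, with fallbacks**

Step 9. What may go wrong is poor facial selectivity in the conjugate addition of hydroperoxide: the stereoelectronically preferred axial approach to C9 lies on the β face, so attack syn to the methyl may compete and would invert C9, and with it the directing hydroxyl of step 11. The fallback sets out from 14 and comes back at 17. Copper-catalysed conjugate borylation (B2pin2, CuCl, NaOtBu, Xantphos, MeOH, THF), in which the bulky ligated boryl copper should add to the less hindered α face with no need for axial attack, would give the 9α-boryl ketone F1. Oxidation with NaBO3·4H2O, which proceeds with retention at carbon, would give the β-hydroxy ketone F2. Condensation with tosylhydrazide would give the tosylhydrazone F3. A Shapiro reaction (n-BuLi in excess, THF, then water), with deprotonation at C8 on the side away from the neopentyl C6 and with the C9 alkoxide unable to leave, would give 17.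

Step 12. What may go wrong is slow or misdirected opening of the epoxide: the required β trajectory at C7 runs 1,3-diaxial to the C5 methyl, so Lewis-acid-induced rearrangement of the epoxide to a ketone or attack at C8 may take over. The fallback sets out from 18 and comes back at 19. The smaller, linear alkynylalane Et2AlC≡CSiMe3 (from lithium (trimethylsilyl)acetylide and Et2AlCl, toluene), a reagent class that opens hindered epoxides trans-diaxially, would give the 7β-(trimethylsilylethynyl) triol F4. K2CO3 in MeOH would give the terminal alkyne F5. Zirconium-catalysed methylalumination (Me3Al, Cp2ZrCl2, CH2Cl2) followed by protonolysis places the methyl on the internal alkyne carbon and would give 19.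

Step 8. What may go wrong is competing scission of the external cyclopropane bond or simple protodesilylative opening of the silyloxycyclopropane (both lead to ring-retained ketones), and over-chlorination by FeCl3. The fallback sets out from 11 and comes back at 14. Dibromocarbene (CHBr3, KOtBu, pentane, −20 °C) would add to the silyl enol ether to give the dibromocyclopropane F6. Its thermal disrotatory electrocyclic ring opening (toluene, reflux, then MeOH), with loss of the endo bromide and of the silyl groups, would give the ring-enlarged 8-bromo enone F7 by a cationic instead of a radical pathway. Palladium-catalysed hydrodebromination (Bu3SnH, Pd(PPh3)4, THF) would give 14.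

**Further compounds**

F1 | step 9 | 2α-hydroxy-4β,5β-dimethyl-9α-(4,4,5,5-tetramethyl-1,3,2-dioxaborolan-2-yl)-10αH-decalin-7-one | O=C1C[C@@H](B2OC(C)(C)C(C)(C)O2)[C@@H]3C[C@@H](O)C[C@H](C)[C@@]3(C)C1
F2 | step 9 | 2α,9α-dihydroxy-4β,5β-dimethyl-10αH-decalin-7-one | O=C1C[C@@H](O)[C@@H]2C[C@@H](O)C[C@H](C)[C@@]2(C)C1
F3 | step 9 | 4-methylbenzenesulfonylhydrazone of F2 | Cc1ccc(cc1)S(=O)(=O)NN=C1C[C@@H](O)[C@@H]2C[C@@H](O)C[C@H](C)[C@@]2(C)C1
F4 | step 12 | 4β,5β-dimethyl-7β-[(trimethylsilyl)ethynyl]-10αH-decalin-2α,8α,9α-triol | C[Si](C)(C)C#C[C@H]1C[C@]2(C)[C@@H](C)C[C@H](O)C[C@H]2[C@H](O)[C@@H]1O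
F5 | step 12 | 7β-ethynyl-4β,5β-dimethyl-10αH-decalin-2α,8α,9α-triol | C#C[C@H]1C[C@]2(C)[C@@H](C)C[C@H](O)C[C@H]2[C@H](O)[C@@H]1O
F6 | step 8 | 8,8-dibromo analogue of 12 (dibromocyclopropane on the α face) | C[Si](C)(C)O[C@]12C(Br)(Br)[C@H]1[C@@H]3C[C@@H](O[Si](C)(C)C)C[C@H](C)[C@@]3(C)C2
F7 | step 8 | 8-bromo-2α-hydroxy-4β,5β-dimethyl-10αH-decal-8-en-7-one | O=C1C(Br)=C[C@@H]2C[C@@H](O)C[C@H](C)[C@@]2(C)C1
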